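**Assumption:** the target is an achiral flavone (no stereocentre, no stereogenic axis), so "single enantiomer" is read as the structure as drawn and no stereocontrol is needed.

**Retrosynthetic overview**
1. Target 12 ← hydrogenolysis of the 5-O-benzyl flavone 11.
2. 11 ← C2–C1' bond between chromone 8 (rings A and C) and the para C–H of phenol 4 (ring B), by a new Tf2O-mediated redox-neutral C2–H arylation.
3. Chromone 8 ← acetophenone 5 by mono-benzylation and enaminone ring closure (ring C is closed onto ring A before ring B is attached).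
4. Phenol 4 ← 1,2,4-trimethoxybenzene 1 by directed ortho-lithiation, borylation and oxidation.

**Route**

Step 1
Reactants: 1 1,2,4-trimethoxybenzene
Product: 4 2,3,6-trimethoxyphenol, via 2,3,6-trimethoxyphenyllithium 2 (not isolated), via dimethyl (2,3,6-trimethoxyphenyl)boronate 3 (not isolated)
Conditions: n-BuLi (1.1 equiv), TMEDA, THF, 0 °C; B(OMe)3, −78 °C → rt; AcOH, 30% aq. H2O2, 0 °C → rt
Reagents that add atoms: hydrogen peroxide, OO (the phenol oxygen of 4); n-butyllithium, [Li]CCCC (Li of 2 only); trimethyl borate, COB(OC)OC (B(OMe)2 group of 3 only)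
Why: Directed ortho-metalation takes the C3–H flanked by two methoxy groups, the aryllithium is trapped on boron, and boronate oxidation (1,2-aryl shift from B to O) gives the phenol; the mildly acidic peroxide protects the electron-rich phenol from base-promoted over-oxidation.

Step 2
Reactants: 5 2',6'-dihydroxy-4'-methoxyacetophenone
Product: 6 1-[2-(benzyloxy)-6-hydroxy-4-methoxyphenyl]ethan-1-one
Conditions: BnBr (1.05 equiv), K2CO3 (1.1 equiv), acetone, reflux
Reagents that add atoms: benzyl bromide, BrCc1ccccc1
Why: Williamson etherification; the two OH groups of 5 are equivalent, and after the first benzylation the remaining OH is locked in a hydrogen bond to the ketone, so the reaction stops at the mono-ether.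

Step 3
Reactants: 6 1-[2-(benzyloxy)-6-hydroxy-4-methoxyphenyl]ethan-1-one
Product: 8 5-(benzyloxy)-7-methoxy-4H-chromen-4-one, via enaminone 7 (not isolated)
Conditions: Me2NCH(OMe)2 (2 equiv), toluene, 100 °C; evaporate; conc. aq. HCl, CH2Cl2, 40 °C
Reagents that add atoms: N,N-dimethylformamide dimethyl acetal, COC(OC)N(C)C
Why: Enaminone chromone synthesis: condensation at the acetyl CH3 gives enaminone 7, then acid-promoted intramolecular oxa-Michael addition of the phenol and loss of dimethylamine closes ring C.

Step 4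
Reactants: 8 5-(benzyloxy)-7-methoxy-4H-chromen-4-one; 4 2,3,6-trimethoxyphenol
Product: 11 5-(benzyloxy)-2-(4-hydroxy-2,3,5-trimethoxyphenyl)-7-methoxy-4H-chromen-4-one, via 4-triflyloxychromenylium triflate 9 (not isolated), via 2-aryl-2H-chromen-4-yl triflate 10 (not isolated)
Conditions: Tf2O (1.0 equiv), 2,6-di-tert-butyl-4-methylpyridine (1.2 equiv), CH2Cl2, −78 °C; then 4 (1.2 equiv), −78 → −20 °C; then Et3N (4 equiv), −20 °C → rt
Reagents that add atoms: trifluoromethanesulfonic anhydride, O=S(=O)(OS(=O)(=O)C(F)(F)F)C(F)(F)F (triflyl group and triflate counter-ion of 9 and 10 only; none of its atoms remain in 11)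
Why: Proposed new method: Tf2O-mediated redox-neutral C2–H arylation of a chromone by the para C–H of a free phenol — Tf2O O-sulfonylates the vinylogous-ester carbonyl of 8 to give benzopyrylium 9, whose unsubstituted C2 (C4 is shielded by OTf and the peri 5-OBn) is attacked in Friedel–Crafts fashion by the only position of 4 para to OH (both ortho positions carry OMe, and the other free position is para only to the twisted, weakly donating 2-OMe) to give racemic enol triflate 10, and Et3N then removes the C2–H in a 1,4-elimination that breaks the O–S bond and expels triflinate CF3SO2−, forming C4=O and C2=C3, so Tf2O is both activator and two-electron oxidant (hexavalent sulfur goes to tetravalent sulfur), no external oxidant meets the oxidation-prone phenol, and the transient C2 stereocentre is erased; the closest known reaction types are Tf2O activation of pyridines (nucleophile addition to an N-triflylpyridinium, then base-induced loss of triflinate from the N-triflyl dihydropyridine) and Friedel–Crafts additions of arenes to 4-siloxybenzopyrylium salts.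

Step 5
Reactants: 11 5-(benzyloxy)-2-(4-hydroxy-2,3,5-trimethoxyphenyl)-7-methoxy-4H-chromen-4-one
Product: 12 5-hydroxy-2-(4-hydroxy-2,3,5-trimethoxyphenyl)-7-methoxy-4H-chromen-4-one
Conditions: H2 (1 atm), Pd/C (10 wt% Pd), EtOAc–MeOH 1:1, rt
Reagents that add atoms: none
Why: Catalytic hydrogenolysis (O-debenzylation) cleaves only the benzylic C–O bond; the methyl ethers, the free phenol and the cross-conjugated pyrone C2=C3 bond are inert at 1 atm when the reaction is stopped at full conversion.

**Compound list**
1 | 1,2,4-trimethoxybenzene | COc1ccc(OC)c(OC)c1 | starting material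
2 | 2,3,6-trimethoxyphenyllithium | COc1ccc(OC)c(OC)c1[Li] | intermediate
3 | dimethyl (2,3,6-trimethoxyphenyl)boronate | COc1ccc(OC)c(OC)c1B(OC)OC | intermediate
4 | 2,3,6-trimethoxyphenol | COc1ccc(OC)c(OC)c1O | intermediate
5 | 2',6'-dihydroxy-4'-methoxyacetophenone | CC(=O)c1c(O)cc(OC)cc1O | starting material
6 | 1-[2-(benzyloxy)-6-hydroxy-4-methoxyphenyl]ethan-1-one | CC(=O)c1c(O)cc(OC)cc1OCc1ccccc1 | intermediate
7 | (E)-1-[2-(benzyloxy)-6-hydroxy-4-methoxyphenyl]-3-(dimethylamino)prop-2-en-1-one | CN(C)/C=C/C(=O)c1c(O)cc(OC)cc1OCc1ccccc1 | intermediate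
8 | 5-(benzyloxy)-7-methoxy-4H-chromen-4-one | COc1cc(OCc2ccccc2)c2c(=O)ccoc2c1 | intermediate
9 | 5-(benzyloxy)-7-methoxy-4-[(trifluoromethanesulfonyl)oxy]chromenylium trifluoromethanesulfonate | COc1cc(OCc2ccccc2)c2c(OS(=O)(=O)C(F)(F)F)cc[o+]c2c1.[O-]S(=O)(=O)C(F)(F)F | intermediate
10 | 5-(benzyloxy)-2-(4-hydroxy-2,3,5-trimethoxyphenyl)-7-methoxy-2H-chromen-4-yl trifluoromethanesulfonate (racemic at C2) | COc1cc(OCc2ccccc2)c2C(OS(=O)(=O)C(F)(F)F)=CC(c3cc(OC)c(O)c(OC)c3OC)Oc2c1 | intermediate
11 | 5-(benzyloxy)-2-(4-hydroxy-2,3,5-trimethoxyphenyl)-7-methoxy-4H-chromen-4-one | COc1cc(OCc2ccccc2)c2c(=O)cc(-c3cc(OC)c(O)c(OC)c3OC)oc2c1 | intermediate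
12 | 5-hydroxy-2-(4-hydroxy-2,3,5-trimethoxyphenyl)-7-methoxy-4H-chromen-4-one (EANPDB:COMP_00065; achiral) | COc1cc(O)c2c(=O)cc(-c3cc(OC)c(O)c(OC)c3OC)oc2c1 | target

**Step count**
Total steps: 5. Longest linear sequence: 4 steps (5 → 6 → 8 → 11 → 12); the ring B arm is 1 → 4 → 11 → 12.

**Three steps most likely to fail, with fallbacks**

Step 4 (the proposed new step). The risks are O-triflyl transfer to the phenol, attack at C4 of the pyrylium, sluggish loss of triflinate from 10, and acid loss of the benzyl ether. The fallback uses only known chemistry, sets out from 4 and 6, and comes back to the route at 12. Duff formylation of 4 (hexamethylenetetramine, CF3CO2H, 80 °C, then aq. HCl) at the only position para to OH gives 4-hydroxy-2,3,5-trimethoxybenzaldehyde F1. Benzylation (BnBr, K2CO3, DMF, rt) gives 4-(benzyloxy)-2,3,5-trimethoxybenzaldehyde F2. Claisen–Schmidt condensation of F2 with acetophenone 6 (KOH, EtOH, rt) gives (E)-1-[2-(benzyloxy)-6-hydroxy-4-methoxyphenyl]-3-[4-(benzyloxy)-2,3,5-trimethoxyphenyl]prop-2-en-1-one F3. Oxidative cyclisation with catalytic I2 in DMSO at 120 °C gives 5-(benzyloxy)-2-[4-(benzyloxy)-2,3,5-trimethoxyphenyl]-7-methoxy-4H-chromen-4-one F4. Hydrogenolysis of F4 under the step 5 conditions removes both benzyl groups and gives target 12.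

Step 3 (chromone formation). The risks are O-methylation of the phenol by the acetal or incomplete cyclisation of the hindered enaminone. The fallback sets out from 6 and comes back at 8. Claisen formylation with NaH and ethyl formate in THF (0 °C → rt) gives the cyclic hemiacetal 5-(benzyloxy)-2-hydroxy-7-methoxychroman-4-one F5, which is dehydrated with catalytic p-TsOH in warm toluene to chromone 8.

Step 5 (debenzylation). The risk is partial reduction of the C2=C3 bond or slow cleavage of the hindered peri ether. The fallback sets out from 11 and comes back at 12: Lewis-acid debenzylation with BCl3 and pentamethylbenzene as cation scavenger in CH2Cl2 at −78 °C, where chelation to the C4 carbonyl speeds cleavage of the 5-O-benzyl group and the methyl ethers survive. This fallback makes no new compound (F0).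

**Further compounds**
F1 | step 4 | 4-hydroxy-2,3,5-trimethoxybenzaldehyde | COc1cc(C=O)c(OC)c(OC)c1O
F2 | step 4 | 4-(benzyloxy)-2,3,5-trimethoxybenzaldehyde | COc1cc(C=O)c(OC)c(OC)c1OCc1ccccc1
F3 | step 4 | (E)-1-[2-(benzyloxy)-6-hydroxy-4-methoxyphenyl]-3-[4-(benzyloxy)-2,3,5-trimethoxyphenyl]prop-2-en-1-one | COc1cc(O)c(C(=O)/C=C/c2cc(OC)c(OCc3ccccc3)c(OC)c2OC)c(OCc2ccccc2)c1
F4 | step 4 | 5-(benzyloxy)-2-[4-(benzyloxy)-2,3,5-trimethoxyphenyl]-7-methoxy-4H-chromen-4-one | COc1cc(OCc2ccccc2)c2c(=O)cc(-c3cc(OC)c(OCc4ccccc4)c(OC)c3OC)oc2c1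
F5 | step 3 | 5-(benzyloxy)-2-hydroxy-7-methoxychroman-4-one (racemic hemiacetal) | COc1cc(OCc2ccccc2)c2C(=O)CC(O)Oc2c1
F0 | step 5 | none | none
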